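The plan rests on cutting the C5–C6 bond of the cyclohexenone ring. The feature exploited is ketone C1 next to quaternary C6, which lies β to the aryl ketone: a 1,4-diketone that a vinylogous α-ketol shift can create. Ring atoms C1–C5 then fold back into a mirror-symmetric cyclopent-3-enol. The precursor is a tetrasubstituted (Z)-aryl enone carrying allyl and 1-hydroxycyclopent-3-enyl groups on C6. One 1,2-shift under a chiral acid enlarges the five-membered ring to six, unveils the C1 ketone and sets C6 and Cα. Both ring CH2 groups being equivalent, only a face of C6 is chosen. The surviving C3=C4 alkene later delivers the enone and the C4 methoxy group.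

Key step: step 4

Atom labels (target numbering, used throughout): C1 ketone, C2=C3, C4 (OMe), C5 (CH2), C6 (quaternary), Cα (side-chain methine next to the aroyl group).

The phosphoric acid antipode that gives (R)-C6 is meant. The sense of induction cannot be derived from precedent, so the first run shows which of the two equally available antipodes to use.

Step 1
Reactants: 1 cyclopent-3-en-1-one; 2 1-propynylmagnesium bromide
Product: 3 1-(prop-1-yn-1-yl)cyclopent-3-en-1-ol
Conditions: 2 (1.2 equiv, 0.5 M in THF), LaCl3·2LiCl (0.3 equiv), THF, −20 → 0 °C; aq NH4Cl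
Reagents that add atoms: 1-propynylmagnesium bromide, CC#C[Mg]Br
Why: Grignard 1,2-addition of an alkynyl nucleophile to a ketone, assisted by the oxophilic lanthanum salt so that carbonyl addition outruns enolisation of the sensitive β,γ-enone and its slide into conjugation; no stereocentre arises because 3 keeps a mirror plane.

Step 2
Reactants: 3 1-(prop-1-yn-1-yl)cyclopent-3-en-1-ol; 4 allylmagnesium bromide; 5 3,4-dimethoxybenzaldehyde
Product: 7 (Z)-1-[1-(3,4-dimethoxyphenyl)-1-hydroxy-2-methylhexa-2,5-dien-3-yl]cyclopent-3-en-1-ol (racemic at the benzylic carbinol), via oxamagnesacyclopentene chelate 6 (not isolated)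
Conditions: 4 (2.3 equiv, 1.0 M in Et2O), toluene co-solvent, 45 °C; then 5 (1.5 equiv), THF, −20 °C → rt; aq NH4Cl/NH3 (pH 8); crude product used directly
Reagents that add atoms: allylmagnesium bromide, C=CC[Mg]Br; 3,4-dimethoxybenzaldehyde, COc1ccc(C=O)cc1OC
Why: Alkoxide-directed anti carbomagnesiation of a propargylic alcohol followed by Grignard addition to an aldehyde: the first equivalent of 4 forms the alkoxide, the second delivers allyl to the alkyne carbon next to the carbinol while magnesium ends on the methyl-bearing carbon inside five-membered chelate 6, which fixes the two carbinol carbons cis on the tetrasubstituted alkene (Z), the benzylic centre being formed racemic and erased in step 3.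

Step 3
Reactants: 7 (Z)-diol (crude)
Product: 8 (Z)-1-(3,4-dimethoxyphenyl)-3-(1-hydroxycyclopent-3-en-1-yl)-2-methylhexa-2,5-dien-1-one
Conditions: activated MnO2 (15 equiv), CH2Cl2, rt
Reagents that add atoms: none
Why: Manganese dioxide oxidation, selective for the doubly activated benzylic and allylic secondary alcohol, should leave the tertiary carbinol, the three alkenes and the Z geometry untouched because the medium is neutral and the acid-labile benzylic alcohol is never ionised.

Step 4
Reactants: 8 (Z)-hydroxy enone
Product: 11 (2R)-2-allyl-2-[(2S)-1-(3,4-dimethoxyphenyl)-1-oxopropan-2-yl]cyclohex-4-en-1-one, via spiro hemiketal 9 (not isolated), via aryl enol 10 (not isolated)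
Conditions: TRIP [3,3'-bis(2,4,6-triisopropylphenyl)-1,1'-binaphthyl-2,2'-diyl hydrogen phosphate] (10 mol %, the enantiomer that delivers 11), toluene, 40 °C
Reagents that add atoms: none
Why: Proposed new method: the phosphoric acid bridges the two oxygen atoms that the Z geometry holds side by side, its P–OH polarising and finally protonating the aroyl oxygen (open form 8 being fed from its resting hemiketal 9) and its P=O accepting the carbinol O–H, so that C6 becomes the electrophilic end of an aryl-stabilised hydroxyallyl cation, one ring CH2 shifts from the carbinol carbon to C6, the carbinol becomes the C1 ketone, and aryl enol 10 is left to be protonated at Cα. The closest known reaction type is the catalytic asymmetric vinylogous α-ketol (semipinacol) rearrangement of β-(1-hydroxycyclobutyl) enones, backed by phosphoric-acid-catalysed pinacol-type shifts; untested are the barely strained five-membered carbinol and the acyclic tetrasubstituted aryl enone, so the driving force is mainly the trade of a twisted enone plus tertiary alcohol for two ketones. The six-membered ring is closed by ring enlargement, a suprafacial 1,2-carbon shift that takes the carbocycle from five to six atoms with C5–C6 as the only new skeletal bond, not by an end-to-end cyclisation. At C6, once the O–H is tied into the enone plane the two ring CH2 groups stand above and below that plane and are enantiotopic, so the aryl-walled pocket of the chiral phosphate decides which one moves and hence which face of C6 is attacked, R being required. At Cα, the acid still bound to enol 10 should return the proton to the face opposite the newly attached C5, which is flanked only by the slim allyl chain, a net anti addition of C5 and H across the Z alkene that gives S. No choice between migrating groups is needed because the mirror symmetry of the cyclopentenol makes them identical, furan formation from the 1,4-diketone is blocked by quaternary C6, and a weak acid in toluene at mild temperature is chosen so that the shift can outrun dehydration of the carbinol, drift of the skipped diene into conjugation and β,γ to α,β isomerisation of 11.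

Step 5
Reactants: 11 (2R)-2-allyl-2-[(2S)-1-(3,4-dimethoxyphenyl)-1-oxopropan-2-yl]cyclohex-4-en-1-one
Product: 12 (1S,4R,6R)-4-allyl-4-[(2S)-1-(3,4-dimethoxyphenyl)-1-oxopropan-2-yl]-7-oxabicyclo[4.1.0]heptan-3-one (oxirane oxygen trans to allyl, cis to the aroylethyl chain)
Conditions: mCPBA (1.05 equiv), CH2Cl2, −10 → 0 °C; wash with aq Na2S2O3/NaHCO3; taken on without chromatography
Reagents that add atoms: mCPBA (3-chloroperoxybenzoic acid), O=C(OO)c1cccc(Cl)c1
Why: Prilezhaev epoxidation, chemoselective because the cis-disubstituted ring alkene is more nucleophilic than the monosubstituted allyl alkene; in the half-chair with the branched aroylethyl group pseudoequatorial, the pseudoaxial allyl group covers one face of C3=C4, so oxygen should arrive on the opposite face and set C3 (S) and C4 (R).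

Step 6
Reactants: 12 β,γ-epoxy ketone
Product: 13 (4R,6R)-6-allyl-6-[(2S)-1-(3,4-dimethoxyphenyl)-1-oxopropan-2-yl]-4-hydroxycyclohex-2-en-1-one
Conditions: Et3N (1.5 equiv), CH2Cl2, 0 °C → rt
Reagents that add atoms: none
Why: Base-induced E1cB-type isomerisation of a β,γ-epoxy ketone, in which loss of a C2 proton expels the C3–O bond to give the C2=C3 enone while the C4–O bond and its configuration stay untouched, the weak amine base sparing the epimerisable Cα centre.

Step 7
Reactants: 13 4-hydroxy enone
Product: 14 (4R,6R)-6-allyl-6-[(2S)-1-(3,4-dimethoxyphenyl)-1-oxopropan-2-yl]-4-methoxycyclohex-2-en-1-one (CNP0199951.1)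
Conditions: MeI (10 equiv), Ag2O (2 equiv), CH2Cl2, 4 Å molecular sieves, dark, rt → 35 °C
Reagents that add atoms: iodomethane, CI
Why: Purdie methylation under essentially neutral conditions alkylates the oxygen without touching the C4–O bond (retention at C4) and avoids alkoxide bases that could epimerise Cα or eliminate the C4 oxygen.

Compound list
1 | cyclopent-3-en-1-one | O=C1CC=CC1 | starting material
2 | 1-propynylmagnesium bromide | CC#C[Mg]Br | starting material
3 | 1-(prop-1-yn-1-yl)cyclopent-3-en-1-ol | CC#CC1(O)CC=CC1 | intermediate
4 | allylmagnesium bromide | C=CC[Mg]Br | starting material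
5 | 3,4-dimethoxybenzaldehyde | COc1ccc(C=O)cc1OC | starting material
6 | 4-allyl-3-methyl-1-oxa-2-magnesaspiro[4.4]nona-3,7-diene (chelate, not isolated) | C=CCC1=C(C)[Mg]OC12CC=CC2 | intermediate
7 | (Z)-1-[1-(3,4-dimethoxyphenyl)-1-hydroxy-2-methylhexa-2,5-dien-3-yl]cyclopent-3-en-1-ol, racemic at the benzylic carbon | C=CC/C(=C(\C)C(O)c1ccc(OC)c(OC)c1)C1(O)CC=CC1 | intermediate
8 | (Z)-1-(3,4-dimethoxyphenyl)-3-(1-hydroxycyclopent-3-en-1-yl)-2-methylhexa-2,5-dien-1-one | C=CC/C(=C(\C)C(=O)c1ccc(OC)c(OC)c1)C1(O)CC=CC1 | intermediate
9 | 4-allyl-2-(3,4-dimethoxyphenyl)-3-methyl-1-oxaspiro[4.4]nona-3,7-dien-2-ol, ring tautomer of 8 with a labile hemiketal centre (not isolated) | C=CCC1=C(C)C(O)(c2ccc(OC)c(OC)c2)OC13CC=CC3 | intermediate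
10 | (2R)-2-allyl-2-[(Z)-1-(3,4-dimethoxyphenyl)-1-hydroxyprop-1-en-2-yl]cyclohex-4-en-1-one (not isolated) | C=CC[C@]1(/C(C)=C(\O)c2ccc(OC)c(OC)c2)CC=CCC1=O | intermediate
11 | (2R)-2-allyl-2-[(2S)-1-(3,4-dimethoxyphenyl)-1-oxopropan-2-yl]cyclohex-4-en-1-one | C=CC[C@]1([C@H](C)C(=O)c2ccc(OC)c(OC)c2)CC=CCC1=O | intermediate
12 | (1S,4R,6R)-4-allyl-4-[(2S)-1-(3,4-dimethoxyphenyl)-1-oxopropan-2-yl]-7-oxabicyclo[4.1.0]heptan-3-one | C=CC[C@]1([C@H](C)C(=O)c2ccc(OC)c(OC)c2)C[C@H]3O[C@H]3CC1=O | intermediate
13 | (4R,6R)-6-allyl-6-[(2S)-1-(3,4-dimethoxyphenyl)-1-oxopropan-2-yl]-4-hydroxycyclohex-2-en-1-one | C=CC[C@]1([C@H](C)C(=O)c2ccc(OC)c(OC)c2)C[C@@H](O)C=CC1=O | intermediate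
14 | (4R,6R)-6-allyl-6-[(2S)-1-(3,4-dimethoxyphenyl)-1-oxopropan-2-yl]-4-methoxycyclohex-2-en-1-one | C=CC[C@]1([C@H](C)C(=O)c2ccc(OC)c(OC)c2)C[C@@H](OC)C=CC1=O | target

Total step count: 7. Longest linear sequence: 7 steps (1 → 14).

Steps most likely to fail

Step 4. The 1,2-shift may be too slow for a barely strained carbinol on a twisted, electron-rich aryl enone. Loss of water from the carbinol, drift of the skipped diene into conjugation, or weak discrimination between the faces of C6 and of the enol could then take over. The fallback uses known chemistry, sets out from 7 and returns at 11. It makes the same C5–C6 bond by the stereospecific semipinacol rearrangement of a 2,3-epoxy alcohol. Hydroxyl-directed epoxidation of the tetrasubstituted alkene of 7 (VO(acac)2, t-BuOOH, CH2Cl2, 0 °C) should give the racemic epoxy diol F1. Dess–Martin periodinane then oxidises the benzylic alcohol to the racemic epoxy ketone F2. ZnBr2 in CH2Cl2 opens the oxirane at C6, the carbon remote from the acyl group, with the ring CH2 entering anti to the departing oxygen, to give the racemic α-hydroxy diketone F3. SmI2 in THF/MeOH at −78 °C removes the α-hydroxyl group and gives 11 as a racemate. Preparative chromatography on a chiral stationary phase separates it from the antipode of 11 F4.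

Step 5. Facial selectivity may be poor or inverted if the two C6 substituents differ too little in their preference for the pseudoaxial site. The fallback sets out from 11 and returns at 13, and C4 is then fixed by SN2 inversion instead of by face selection. Material oxidised syn to the allyl group, the epimeric epoxide F5, is carried through the same Et3N opening to the C4-epimeric hydroxy enone F6, which is separated from 13 by chromatography. A Mitsunobu reaction (4-nitrobenzoic acid, PPh3, DIAD, THF, 0 °C) inverts it to the (4R)-4-nitrobenzoate F7. Brief methanolysis (K2CO3, MeOH, 0 °C) then releases 13.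

Step 2. Capture of the hindered, chelated alkenylmagnesium by the aldehyde may be sluggish in competition with leftover allyl Grignard reagent. Acid-triggered cyclodehydration of the easily ionised diol may also occur during work-up. The fallback sets out from 3 and returns at 8, bypassing 7 and the MnO2 step. Chelate 6 is generated as before but quenched with excess CO2, a small electrophile. Work-up with dilute HCl closes the spiro butenolide F8. Commercial 3,4-dimethoxyphenylmagnesium bromide (1.05 equiv, THF, −78 → −40 °C) then adds once to the lactone carbonyl, conjugate addition being blocked by the fully substituted β-carbon. This gives hemiketal 9, the ring tautomer of 8.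

Further compounds
F1 | step 4 | racemic [3-allyl-3-(1-hydroxycyclopent-3-en-1-yl)-2-methyloxiran-2-yl](3,4-dimethoxyphenyl)methanol, carbinol groups cis on the oxirane, enantiomer leading to 11 drawn | C=CC[C@@]1(O[C@@]1(C)C(O)c2ccc(OC)c(OC)c2)C3(O)CC=CC3
F2 | step 4 | racemic [3-allyl-3-(1-hydroxycyclopent-3-en-1-yl)-2-methyloxiran-2-yl](3,4-dimethoxyphenyl)methanone, enantiomer leading to 11 drawn | C=CC[C@@]1(O[C@@]1(C)C(=O)c2ccc(OC)c(OC)c2)C3(O)CC=CC3
F3 | step 4 | racemic 2-allyl-2-[1-(3,4-dimethoxyphenyl)-2-hydroxy-1-oxopropan-2-yl]cyclohex-4-en-1-one, (2R, side chain 2R) enantiomer drawn | C=CC[C@]1([C@@](C)(O)C(=O)c2ccc(OC)c(OC)c2)CC=CCC1=O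
F4 | step 4 | (2S)-2-allyl-2-[(2R)-1-(3,4-dimethoxyphenyl)-1-oxopropan-2-yl]cyclohex-4-en-1-one, antipode of 11 | C=CC[C@@]1([C@@H](C)C(=O)c2ccc(OC)c(OC)c2)CC=CCC1=O
F5 | step 5 | (1R,4R,6S)-4-allyl-4-[(2S)-1-(3,4-dimethoxyphenyl)-1-oxopropan-2-yl]-7-oxabicyclo[4.1.0]heptan-3-one, oxirane oxygen cis to allyl | C=CC[C@]1([C@H](C)C(=O)c2ccc(OC)c(OC)c2)C[C@@H]3O[C@@H]3CC1=O
F6 | step 5 | (4S,6R)-6-allyl-6-[(2S)-1-(3,4-dimethoxyphenyl)-1-oxopropan-2-yl]-4-hydroxycyclohex-2-en-1-one | C=CC[C@]1([C@H](C)C(=O)c2ccc(OC)c(OC)c2)C[C@H](O)C=CC1=O
F7 | step 5 | (1R,5R)-5-allyl-5-[(2S)-1-(3,4-dimethoxyphenyl)-1-oxopropan-2-yl]-4-oxocyclohex-2-en-1-yl 4-nitrobenzoate | C=CC[C@]1([C@H](C)C(=O)c2ccc(OC)c(OC)c2)C[C@@H](OC(=O)c3ccc(cc3)[N+](=O)[O-])C=CC1=O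
F8 | step 2 | 4-allyl-3-methyl-1-oxaspiro[4.4]nona-3,7-dien-2-one | C=CCC1=C(C)C(=O)OC12CC=CC2
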